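## Plan

1. Retrosynthesis: the C8–C(CH3)2 bond is cut last (back to a 7-O-prenyl ether, aromatic Claisen). Next the O1–C8a aryl ether bond of the γ-pyranone (ring C) is cut, then C3–C4 (aldol/oxidation) and C2–C3 (alkoxymethyl anion addition). This leaves an A-ring bromobenzaldehyde and a B-ring chromene aldehyde.
2. Enabling feature: C8a is one of three oxygen-bearing carbons of the phloroglucinol ring A. With bromine on C8a and ethers on C5 and C7, the enol oxygen attached to C2 can only close onto C8a, so no choice between the two ortho oxygens arises.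
3. Forward order: the 2H-pyran of ring B is closed first (propargyl ether Claisen/electrocyclisation). The C2–C3–C4 chain is then built up to a 2-alkoxy-1,3-diketone, copper closes ring C, and the 7-O-prenyl group is shifted to C8.
4. Stereochemistry: the target has no stereogenic element. The sp3 centres that appear in 16, 19, 20 and 24 are racemic and all become sp2 again.

Key step: step 12

Remark on the chemistry: Broussonol A is achiral, so "single enantiomer" is met by the constitution alone and no asymmetric step is planned. Tributyl[(methoxymethoxy)methyl]stannane (15) and IBX are taken as purchasable reagents.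

## Route

Step 1
Reactants: 1 1-bromo-3,5-dimethoxybenzene
Product: 3 2-bromo-4,6-dimethoxybenzaldehyde, via iminium chloride 2 (not isolated)
Conditions: POCl3, DMF, 0 → 90 °C; then ice-water
Reagents that add atoms: N,N-dimethylformamide CN(C)C=O; water O
Why: Vilsmeier–Haack formylation: the chloroiminium ion from DMF and POCl3 should attack the carbon para to one methoxy group and ortho to the other (next to Br) rather than the crowded carbon between the two methoxy groups, and water hydrolyses iminium salt 2 to the aldehyde.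

Step 2
Reactants: 3 2-bromo-4,6-dimethoxybenzaldehyde
Product: 4 2-bromo-4,6-dihydroxybenzaldehyde
Conditions: BBr3 (4 equiv), CH2Cl2, −78 °C → rt; then H2O
Reagents that add atoms: none
Why: Lewis-acid cleavage of aryl methyl ethers (BBr3 demethylation) should free both phenols, the one ortho to the formyl group fastest through chelation, while the C–Br bond and the aldehyde come through the aqueous work-up unchanged.

Step 3
Reactants: 4 2-bromo-4,6-dihydroxybenzaldehyde; 5 prenyl bromide (1-bromo-3-methylbut-2-ene)
Product: 6 2-bromo-6-hydroxy-4-[(3-methylbut-2-en-1-yl)oxy]benzaldehyde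
Conditions: 5 (1.05 equiv), K2CO3 (1.0 equiv), acetone, rt
Reagents that add atoms: prenyl bromide CC(C)=CCBr
Why: Williamson etherification under limiting base: the 6-OH is locked in a hydrogen bond to the formyl oxygen, so the more acidic and more exposed para 4-OH should be alkylated selectively, as is usual for 2,4-dihydroxybenzaldehydes.

Step 4
Reactants: 6 2-bromo-6-hydroxy-4-[(3-methylbut-2-en-1-yl)oxy]benzaldehyde
Product: 7 2-bromo-6-(methoxymethoxy)-4-[(3-methylbut-2-en-1-yl)oxy]benzaldehyde
Conditions: MOMCl, iPr2NEt, DMAP (cat.), CH2Cl2, 0 → 40 °C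
Reagents that add atoms: chloromethyl methyl ether COCCl
Why: Base-mediated O-alkylation with MOMCl (acetal protection) should cap the remaining chelated phenol as an ether that withstands the enolate, oxidation and copper steps and can later be removed selectively from its position peri to the C4 carbonyl.

Step 5
Reactants: 8 3,4-dihydroxybenzaldehyde; 9 3-chloro-3-methylbut-1-yne
Product: 10 3-hydroxy-4-[(2-methylbut-3-yn-2-yl)oxy]benzaldehyde
Conditions: 9 (1.3 equiv), K2CO3 (1.05 equiv), KI (cat.), acetone, reflux
Reagents that add atoms: 3-chloro-3-methylbut-1-yne C#CC(C)(C)Cl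
Why: O-Alkylation of a phenoxide with a tertiary propargylic chloride: with one equivalent of carbonate only the more acidic 4-OH (para to the formyl group) is ionised, which is the basis of the well-known 4-O-selective alkylation of 3,4-dihydroxybenzaldehyde.

Step 6
Reactants: 10 3-hydroxy-4-[(2-methylbut-3-yn-2-yl)oxy]benzaldehyde
Product: 11 3-(methoxymethoxy)-4-[(2-methylbut-3-yn-2-yl)oxy]benzaldehyde
Conditions: MOMCl, iPr2NEt, CH2Cl2, 0 °C → rt
Reagents that add atoms: chloromethyl methyl ether COCCl
Why: Routine MOM acetal formation on an unhindered phenol, which keeps the future 8-OH of the chromene inert through the thermal, organolithium and basic steps.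

Step 7
Reactants: 11 3-(methoxymethoxy)-4-[(2-methylbut-3-yn-2-yl)oxy]benzaldehyde
Product: 14 8-(methoxymethoxy)-2,2-dimethyl-2H-chromene-6-carbaldehyde, via allenyl phenol 12 (not isolated), via ortho-quinone methide 13 (not isolated)
Conditions: PhNEt2, 190 °C
Reagents that add atoms: none
Why: Thermal aryl propargyl ether Claisen cascade: a [3,3] shift to the only free ortho carbon and enolisation give allenyl phenol 12, a 1,5-hydrogen shift gives ortho-quinone methide 13, and oxa-6π electrocyclisation closes the 2,2-dimethyl-2H-pyran ring (standard chromene synthesis).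

Step 8
Reactants: 14 8-(methoxymethoxy)-2,2-dimethyl-2H-chromene-6-carbaldehyde; 15 tributyl[(methoxymethoxy)methyl]stannane
Product: 16 2-(methoxymethoxy)-1-[8-(methoxymethoxy)-2,2-dimethyl-2H-chromen-6-yl]ethan-1-ol (racemic)
Conditions: 15, n-BuLi, THF, −78 °C; then 14, −78 °C; H2O
Reagents that add atoms: tributyl[(methoxymethoxy)methyl]stannane CCCC[Sn](CCCC)(CCCC)COCOC
Why: Tin–lithium exchange gives (methoxymethoxy)methyllithium, a hydroxymethyl anion equivalent whose 1,2-addition to aryl aldehydes is well established; the carbinol centre forms as a racemate and is oxidised away in step 9.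

Step 9
Reactants: 16 2-(methoxymethoxy)-1-[8-(methoxymethoxy)-2,2-dimethyl-2H-chromen-6-yl]ethan-1-ol
Product: 17 2-(methoxymethoxy)-1-[8-(methoxymethoxy)-2,2-dimethyl-2H-chromen-6-yl]ethan-1-one
Conditions: IBX, EtOAc, 75 °C
Reagents that add atoms: none
Why: IBX oxidation of a benzylic secondary alcohol to the aryl ketone under neutral conditions that leave MOM acetals and the chromene double bond untouched.

Step 10
Reactants: 17 2-(methoxymethoxy)-1-[8-(methoxymethoxy)-2,2-dimethyl-2H-chromen-6-yl]ethan-1-one; 7 2-bromo-6-(methoxymethoxy)-4-[(3-methylbut-2-en-1-yl)oxy]benzaldehyde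
Product: 19 3-[2-bromo-6-(methoxymethoxy)-4-[(3-methylbut-2-en-1-yl)oxy]phenyl]-3-hydroxy-2-(methoxymethoxy)-1-[8-(methoxymethoxy)-2,2-dimethyl-2H-chromen-6-yl]propan-1-one (diastereomer mixture), via lithium enolate 18 (not isolated)
Conditions: LiHMDS, THF, −78 °C; then 7, −78 °C; AcOH
Reagents that add atoms: none
Why: Crossed aldol addition: the chelated lithium enolate of the α-alkoxy ketone (its only enolisable site) should add to the non-enolisable, hindered but reactive aldehyde 7; the two new stereocentres form as racemic diastereomers, which does not matter because both centres become sp2 in steps 11 and 12.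

Step 11
Reactants: 19 aldol adduct (diastereomer mixture)
Product: 20 1-[2-bromo-6-(methoxymethoxy)-4-[(3-methylbut-2-en-1-yl)oxy]phenyl]-2-(methoxymethoxy)-3-[8-(methoxymethoxy)-2,2-dimethyl-2H-chromen-6-yl]propane-1,3-dione (racemic)
Conditions: IBX, EtOAc, 75 °C
Reagents that add atoms: none
Why: IBX oxidation of a β-hydroxy ketone to the 1,3-diketone, a standard reagent for this change that does not over-oxidise the acidic C2–H; the remaining C2 centre is racemic and enolisable.

Step 12
Reactants: 20 1-[2-bromo-6-(methoxymethoxy)-4-[(3-methylbut-2-en-1-yl)oxy]phenyl]-2-(methoxymethoxy)-3-[8-(methoxymethoxy)-2,2-dimethyl-2H-chromen-6-yl]propane-1,3-dione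
Product: 22 3,5-bis(methoxymethoxy)-2-[8-(methoxymethoxy)-2,2-dimethyl-2H-chromen-6-yl]-7-[(3-methylbut-2-en-1-yl)oxy]-4H-chromen-4-one, via potassium enolate 21 (not isolated)
Conditions: CuI (10 mol %), 1,10-phenanthroline (20 mol %), K2CO3 (2 equiv), dry DMF, 90 °C, N2
Reagents that add atoms: none
Why: Carbonate converts the diketone into potassium enolate 21, which binds Cu(I); the C–Br bond ortho to the aryl ketone then adds oxidatively with help from the neighbouring carbonyl, and C–O reductive elimination from the aryl-copper enolate forges O1–C8a. The closest known reaction is the copper-catalysed intramolecular Ullmann O-arylation of 1-(2-haloaryl)-1,3-diketones to flavones. The γ-pyranone closes as a six-membered ring by ipso-substitution at C8a by the enol oxygen of the B-ring-side carbonyl, with the C4a–C8a bond inside the new ring and the C–Br bond outside it. No stereocentre is formed; the single sp3 centre of 20 becomes the sp2 C3 of the flavone, which already carries its oxygen. The step needs O- rather than C-arylation and attack by the distal oxygen only: C-arylation or attack by the proximal carbonyl oxygen would require a four-membered ring, and the other ortho carbon of ring A bears a MOM ether, not a halide, so only C8a can react. The ligated catalyst with carbonate in dry DMF should keep hydrodebromination and retro-Claisen cleavage of the diketone in check.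

Step 13
Reactants: 22 3,5-bis(methoxymethoxy)-2-[8-(methoxymethoxy)-2,2-dimethyl-2H-chromen-6-yl]-7-[(3-methylbut-2-en-1-yl)oxy]-4H-chromen-4-one
Product: 23 5-hydroxy-3-(methoxymethoxy)-2-[8-(methoxymethoxy)-2,2-dimethyl-2H-chromen-6-yl]-7-[(3-methylbut-2-en-1-yl)oxy]-4H-chromen-4-one
Conditions: HCl (1.25 M in MeOH, 2 equiv), MeOH–CH2Cl2, 0 °C → rt, quenched (NaHCO3) once 22 is consumed
Reagents that add atoms: none
Why: Acid-catalysed acetal exchange with methanol: the MOM ether peri to the C4 carbonyl should cleave far faster than the other two because the carbonyl hydrogen-bonds the departing phenol oxygen, a selectivity well known for MOM ethers ortho to aryl ketones.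

Step 14
Reactants: 23 5-hydroxy-3-(methoxymethoxy)-2-[8-(methoxymethoxy)-2,2-dimethyl-2H-chromen-6-yl]-7-[(3-methylbut-2-en-1-yl)oxy]-4H-chromen-4-one
Product: 25 5,7-dihydroxy-3-(methoxymethoxy)-2-[8-(methoxymethoxy)-2,2-dimethyl-2H-chromen-6-yl]-8-(2-methylbut-3-en-2-yl)-4H-chromen-4-one, via ortho-dienone 24 (not isolated)
Conditions: PhNEt2, 190 °C (sealed tube), short reaction time
Reagents that add atoms: none
Why: Aromatic Claisen rearrangement: a suprafacial [3,3] shift delivers the dimethyl-substituted terminus of the prenyl group to C8 with allylic inversion (ortho-dienone 24) and tautomerisation restores the phenol; 7-allyloxy chromones whose 5-OH is chelated to C4=O are expected to rearrange mainly to C8, the carbon between O7 and O1, and the basic solvent suppresses acid-induced cyclisation of the product.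

Step 15
Reactants: 25 5,7-dihydroxy-3-(methoxymethoxy)-2-[8-(methoxymethoxy)-2,2-dimethyl-2H-chromen-6-yl]-8-(2-methylbut-3-en-2-yl)-4H-chromen-4-one
Product: 26 Broussonol A, 3,5,7-trihydroxy-2-(8-hydroxy-2,2-dimethyl-2H-chromen-6-yl)-8-(2-methylbut-3-en-2-yl)-4H-chromen-4-one
Conditions: 3 M aq. HCl, MeOH, 45 °C
Reagents that add atoms: none
Why: Acid-catalysed acetal exchange removes the two remaining MOM ethers under dilute HCl/MeOH, conditions that 2,2-dimethylchromenes and ortho-(1,1-dimethylallyl)phenols are known to tolerate.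

## Compound list

1 | 1-bromo-3,5-dimethoxybenzene | COc1cc(Br)cc(OC)c1 | starting material
2 | (2-bromo-4,6-dimethoxybenzylidene)dimethyliminium chloride (not isolated) | C[N+](C)=Cc1c(Br)cc(OC)cc1OC.[Cl-] | intermediate
3 | 2-bromo-4,6-dimethoxybenzaldehyde | COc1cc(Br)c(C=O)c(OC)c1 | intermediate
4 | 2-bromo-4,6-dihydroxybenzaldehyde | Oc1cc(Br)c(C=O)c(O)c1 | intermediate
5 | prenyl bromide (1-bromo-3-methylbut-2-ene) | CC(C)=CCBr | starting material
6 | 2-bromo-6-hydroxy-4-[(3-methylbut-2-en-1-yl)oxy]benzaldehyde | CC(C)=CCOc1cc(Br)c(C=O)c(O)c1 | intermediate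
7 | 2-bromo-6-(methoxymethoxy)-4-[(3-methylbut-2-en-1-yl)oxy]benzaldehyde | CC(C)=CCOc1cc(Br)c(C=O)c(OCOC)c1 | intermediate
8 | 3,4-dihydroxybenzaldehyde | O=Cc1ccc(O)c(O)c1 | starting material
9 | 3-chloro-3-methylbut-1-yne | C#CC(C)(C)Cl | starting material
10 | 3-hydroxy-4-[(2-methylbut-3-yn-2-yl)oxy]benzaldehyde | C#CC(C)(C)Oc1ccc(C=O)cc1O | intermediate
11 | 3-(methoxymethoxy)-4-[(2-methylbut-3-yn-2-yl)oxy]benzaldehyde | C#CC(C)(C)Oc1ccc(C=O)cc1OCOC | intermediate
12 | 4-hydroxy-3-(methoxymethoxy)-5-(3-methylbuta-1,2-dien-1-yl)benzaldehyde (allenyl phenol, not isolated) | CC(C)=C=Cc1cc(C=O)cc(OCOC)c1O | intermediate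
13 | 5-(methoxymethoxy)-3-(3-methylbut-2-en-1-ylidene)-4-oxocyclohexa-1,5-diene-1-carbaldehyde (ortho-quinone methide, not isolated) | O=C1C(OCOC)=CC(C=O)=CC1=CC=C(C)C | intermediate
14 | 8-(methoxymethoxy)-2,2-dimethyl-2H-chromene-6-carbaldehyde | COCOc1cc(C=O)cc2C=CC(C)(C)Oc12 | intermediate
15 | tributyl[(methoxymethoxy)methyl]stannane | CCCC[Sn](CCCC)(CCCC)COCOC | starting material
16 | 2-(methoxymethoxy)-1-[8-(methoxymethoxy)-2,2-dimethyl-2H-chromen-6-yl]ethan-1-ol (racemic) | COCOCC(O)c1cc(OCOC)c2OC(C)(C)C=Cc2c1 | intermediate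
17 | 2-(methoxymethoxy)-1-[8-(methoxymethoxy)-2,2-dimethyl-2H-chromen-6-yl]ethan-1-one | COCOCC(=O)c1cc(OCOC)c2OC(C)(C)C=Cc2c1 | intermediate
18 | lithium (Z)-enolate of 17 (not isolated) | [Li+].[O-]/C(=C\OCOC)c1cc(OCOC)c2OC(C)(C)C=Cc2c1 | intermediate
19 | 3-[2-bromo-6-(methoxymethoxy)-4-[(3-methylbut-2-en-1-yl)oxy]phenyl]-3-hydroxy-2-(methoxymethoxy)-1-[8-(methoxymethoxy)-2,2-dimethyl-2H-chromen-6-yl]propan-1-one (racemic mixture of diastereomers) | COCOC(C(O)c1c(Br)cc(OCC=C(C)C)cc1OCOC)C(=O)c1cc(OCOC)c2OC(C)(C)C=Cc2c1 | intermediate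
20 | 1-[2-bromo-6-(methoxymethoxy)-4-[(3-methylbut-2-en-1-yl)oxy]phenyl]-2-(methoxymethoxy)-3-[8-(methoxymethoxy)-2,2-dimethyl-2H-chromen-6-yl]propane-1,3-dione (racemic, enolisable) | COCOC(C(=O)c1cc(OCOC)c2c(c1)C=CC(C)(C)O2)C(=O)c1c(Br)cc(OCC=C(C)C)cc1OCOC | intermediate
21 | potassium enolate of 20, oxygen on the B-ring-side carbon (not isolated) | [K+].[O-]C(=C(OCOC)C(=O)c1c(Br)cc(OCC=C(C)C)cc1OCOC)c1cc(OCOC)c2c(c1)C=CC(C)(C)O2 | intermediate
22 | 3,5-bis(methoxymethoxy)-2-[8-(methoxymethoxy)-2,2-dimethyl-2H-chromen-6-yl]-7-[(3-methylbut-2-en-1-yl)oxy]-4H-chromen-4-one | CC(C)=CCOc1cc(OCOC)c2c(=O)c(OCOC)c(-c3cc(OCOC)c4c(c3)C=CC(C)(C)O4)oc2c1 | intermediate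
23 | 5-hydroxy-3-(methoxymethoxy)-2-[8-(methoxymethoxy)-2,2-dimethyl-2H-chromen-6-yl]-7-[(3-methylbut-2-en-1-yl)oxy]-4H-chromen-4-one | CC(C)=CCOc1cc(O)c2c(=O)c(OCOC)c(-c3cc(OCOC)c4c(c3)C=CC(C)(C)O4)oc2c1 | intermediate
24 | 5-hydroxy-3-(methoxymethoxy)-2-[8-(methoxymethoxy)-2,2-dimethyl-2H-chromen-6-yl]-8-(2-methylbut-3-en-2-yl)-8H-chromene-4,7-dione (ortho-dienone, racemic at C8, not isolated) | C=CC(C)(C)C1C(=O)C=C(O)C2=C1OC(-c1cc(OCOC)c3c(c1)C=CC(C)(C)O3)=C(OCOC)C2=O | intermediate
25 | 5,7-dihydroxy-3-(methoxymethoxy)-2-[8-(methoxymethoxy)-2,2-dimethyl-2H-chromen-6-yl]-8-(2-methylbut-3-en-2-yl)-4H-chromen-4-one | C=CC(C)(C)c1c(O)cc(O)c2c(=O)c(OCOC)c(-c3cc(OCOC)c4c(c3)C=CC(C)(C)O4)oc12 | intermediate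
26 | Broussonol A, 3,5,7-trihydroxy-2-(8-hydroxy-2,2-dimethyl-2H-chromen-6-yl)-8-(2-methylbut-3-en-2-yl)-4H-chromen-4-one (achiral) | C=CC(C)(C)c1c(O)cc(O)c2c(=O)c(O)c(-c3cc(O)c4c(c3)C=CC(C)(C)O4)oc12 | target

## Step count

Total: 15 steps. Longest linear sequence: 11 steps (steps 5–15, from 3,4-dihydroxybenzaldehyde); the A-ring branch (steps 1–4) joins at step 10.

## Steps most likely to fail

**Step 12 (copper-catalysed ring closure).** The hot carbonate medium may cleave the crowded 2-alkoxy-1,3-diketone by retro-Claisen fragmentation. The C–Br bond may be reduced instead of coupled, or oxidative addition at the electron-rich bromoarene may stall. The fallback sets out from 20 and returns at 23; it makes the O1–C8a bond by condensation instead of cross-coupling. Miyaura borylation of 20 (B2pin2, PdCl2(dppf), KOAc, dioxane, 85 °C) should give the arylboronic pinacol ester F1. Oxidation with NaBO3·4H2O in THF–H2O at rt should give the 2-hydroxyaryl diketone F2, which sits in equilibrium with its cyclic hemiketal. Catalytic TsOH in MeOH at rt should then cyclodehydrate F2 in a Baker–Venkataraman-type closure. The same acid is expected to strip the peri MOM ether, so the sequence rejoins the route at 23. Loss of that MOM group before ring closure does no harm, because both ortho oxygens then lead to the same flavone.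

**Step 14 (Claisen rearrangement).** The allyl unit may migrate to C6 instead of C8. The hot ortho-(1,1-dimethylallyl)phenol may also react further, by abnormal Claisen rearrangement or by ring closure onto the 7-OH. The fallback sets out from 22 and returns at 26; it changes the directing element instead of the temperature. The rearrangement is run on 22, in which O5 is still an acetal and no chelate biases ring A. Bond fixation then comes only from the O1–C8a=C4a–C4=O vinylogous ester, as in 7-allyloxyflavones without a 5-OH. This should give the 7-hydroxy-8-(2-methylbut-3-en-2-yl) tris-MOM flavone F3. HCl/MeOH as in step 15 then removes all three MOM groups and gives 26.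

**Step 15 (final MOM removal).** Under acid the 7-OH may add to the protonated 1,1-dimethylallyl alkene and close a dihydrofuran. Methanol may also add across the chromene double bond before the last MOM group has left. The fallback sets out from 23 and returns at 26; it reverses the order so that no acid touches the tert-allyl phenol. The two remaining MOM ethers of 23 are cleaved first (HCl, MeOH, rt). The 7-O-prenyl ether sits on a vinylogous-acid oxygen and is expected to tolerate brief, dilute acid. This gives the 3,5,8′-triol 7-prenyl ether F4. The thermal Claisen rearrangement (PhNEt2, 190 °C) is then the last step and gives 26 directly.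

## Further compounds

F1 | step 12 | 1-[2-(4,4,5,5-tetramethyl-1,3,2-dioxaborolan-2-yl)-6-(methoxymethoxy)-4-[(3-methylbut-2-en-1-yl)oxy]phenyl]-2-(methoxymethoxy)-3-[8-(methoxymethoxy)-2,2-dimethyl-2H-chromen-6-yl]propane-1,3-dione | COCOC(C(=O)c1cc(OCOC)c2c(c1)C=CC(C)(C)O2)C(=O)c1c(B2OC(C)(C)C(C)(C)O2)cc(OCC=C(C)C)cc1OCOC
F2 | step 12 | 1-[2-hydroxy-6-(methoxymethoxy)-4-[(3-methylbut-2-en-1-yl)oxy]phenyl]-2-(methoxymethoxy)-3-[8-(methoxymethoxy)-2,2-dimethyl-2H-chromen-6-yl]propane-1,3-dione | COCOC(C(=O)c1cc(OCOC)c2c(c1)C=CC(C)(C)O2)C(=O)c1c(O)cc(OCC=C(C)C)cc1OCOC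
F3 | step 14 | 7-hydroxy-3,5-bis(methoxymethoxy)-2-[8-(methoxymethoxy)-2,2-dimethyl-2H-chromen-6-yl]-8-(2-methylbut-3-en-2-yl)-4H-chromen-4-one | C=CC(C)(C)c1c(O)cc(OCOC)c2c(=O)c(OCOC)c(-c3cc(OCOC)c4c(c3)C=CC(C)(C)O4)oc12
F4 | step 15 | 3,5-dihydroxy-2-(8-hydroxy-2,2-dimethyl-2H-chromen-6-yl)-7-[(3-methylbut-2-en-1-yl)oxy]-4H-chromen-4-one | CC(C)=CCOc1cc(O)c2c(=O)c(O)c(-c3cc(O)c4c(c3)C=CC(C)(C)O4)oc2c1
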